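## The problem

The target is an open C25 chain with a 2-hydroxy-2,6,6-trimethylcyclohexyl ring (ring A) at one end and a 4-(hydroxymethyl)butenolide (ring B) at the other. The rings are not fused, so this is a chain-building problem. Ring A carries the vicinal pair C1 (S, the CH bearing the chain) and C2 (S, the tertiary carbinol), with chain and hydroxyl trans; these two can control each other if they are formed in one event. The third stereocentre, C5 of ring B (R), lies ten bonds away, so neither stereochemical island can direct the other and each must be set absolutely. The 6′E alkene has the ordinary terpenoid geometry, but the 2′Z alkene carrying CH2OH is the less stable isomer and needs a kinetically controlled method. The fragile parts are ring B (its C5–H is γ to the carbonyl, so base can racemise it through the 2-oxidofuran, and hydrides or nucleophiles attack the lactone), the tertiary alcohol (ionisation under strong acid) and the two primary allylic hydroxyls. The enabling feature is the five-carbon run made of the alkene CH (C2′), the CH2 next to it (C1′), C5 and C4 of ring B and the C4 hydroxymethyl carbon. It is oxygenated on its last three carbons exactly as a 2-deoxypentose with an R centre at C3, so an olefination of the sugar aldehyde can create the Z alkene while the sugar supplies C5.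

## Retrosynthesis

Target 26 is traced to its tris-silyl ether 25 by cutting three O–Si bonds. Silyl groups are preferred to esters or benzyl ethers because they can be removed by buffered fluoride, which is the only kind of final step ring B tolerates. The skeleton is unchanged, but ring B can then be closed on a substrate with no free hydroxyl.

In 25 the lactone C–O bond and the ring C=C bond are cut, removing a two-carbon unit and leaving the α-hydroxy ketone 23. The neighbouring options are to carry an intact butenolide through the route or to lactonise a Z-enoic acid. The first would expose C5–H to the base and hydride used earlier, and the second would need another geometry-controlled olefination of the ketone. The forward reaction must acylate a hindered secondary hydroxyl with a two-carbon ketene ylide and close the ring by intramolecular Wittig reaction without enolising the ketone.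

From 23 back to the enoate 18 no C–C bond is cut; compounds 22, 21, 20 and 19 only adjust oxidation level and protection. The sugar oxygens are mapped as follows: the PMB-protected O3 becomes the lactone oxygen, C4 becomes the ketone and C5 becomes the silyloxymethyl group, while the ester becomes the chain CH2OH. This ordering keeps the acid step (acetonide removal) before the acid-labile primary silyl ethers are installed. The forward steps must discriminate primary from secondary hydroxyls and remove the PMB group after oxidation.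

Enoate 18 is cut at the C=C bond between the α-carbon and the sugar-derived CH, giving phosphonate 12 and aldehyde 17. Cutting the adjacent CH–CH2 bond would require an alkyl metal or radical β to the C5 oxygen, and cutting on the other side of the alkene would leave the Z geometry unsolved. This cut falls on the bond whose geometry is the problem and divides the molecule into two halves, each holding one stereochemical island. The forward reaction must be Z-selective and must not epimerise or eliminate the β-alkoxy aldehyde.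

Aldehyde 17 is traced through dithiane 16, alcohol 15 and triol 14 to 2-deoxy-L-ribose 13 without any C–C bond change. Opening the lactol as a dithioacetal exposes the three hydroxyls, the terminal diol is tied up as an acetonide, and the one remaining hydroxyl is the one that must become the lactone oxygen.

Phosphonate 12 is cut at the bond between the phosphonate carbon and the chain CH2, giving iodide 10 and the commercial phosphonoacetate 11. Forming the C–P bond last would need a less established phosphonylation of an ester enolate; the alkylation asks only for an SN2 reaction of a stabilised anion at a primary iodide.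

Iodide 10 comes from alcohol 9, whose E alkene is cut at both the C–CH3 bond and the =CH–CH2 bond, leading to the terminal alkyne 6. Olefination of methyl ketone 4 or a Claisen route from it would give E/Z mixtures at this methyl-branched alkene, whereas syn carbometalation of an alkyne fixes the geometry mechanistically. Alkyne 6 is traced to ketone 4 and then to hydroxy ketone 3.

Hydroxy ketone 3 is traced through enol ether 2 to (E)-geranylacetone 1 by cutting the ring A bond between CH and C(CH3)2 and the tertiary C–O bond. No stepwise ring synthesis competes with a cyclisation that makes the carbocycle and both ring stereocentres from an achiral commodity. The forward reaction must control the absolute sense of folding.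

## Roads not taken

Alternative 1: The cut is the ring A C–C bond and the tertiary C–O bond, made together by proton-initiated cation–olefin cyclisation of 1 to the bicyclic enol ether A1. Its merit is that the carbocycle and both ring stereocentres arise in one step, with the trans relationship following from anti addition across the E alkene. Its weak point as an organising idea is that it solves only the C13 ring portion. The Z-hydroxymethyl alkene and the remote C5 centre are untouched and would have to come from a long linear extension. Absolute control also depends on a chiral proton source acting on an unfunctionalised alkene. For ring A it is as good as any plan can be, and the chosen route uses the same cyclisation as its first step (A1 is the same compound as 2). What the chosen plan adds is a convergent union that settles the geometry and the second island at once.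

Alternative 2: The cut is the bond between the Z-alkene CH and the CH2 attached to ring B. The forward step couples the alkenyl iodide A3 with the N-hydroxyphthalimide ester A4 at a cathode under NiCl2·6H2O/bipyridine catalysis, with loss of CO2, to give the bis-silyl ether A2. This road is more convergent than the chosen one: both halves are complete before the union and only desilylation follows, against seven steps after the olefination here. Its weak points are structural. The radical or alkylnickel species from A4 sits β to the lactone oxygen and can fragment by opening ring B. A4 itself has acidic α-protons with a β-carboxylate leaving group. The Z geometry is only moved into the separate synthesis of A3, and the C5 centre needs its own asymmetric synthesis. Against the better step economy, the chosen plan sets a union of known kinetic selectivity, a pool-derived stereocentre, and a butenolide that is formed only after all basic and reductive steps.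

Alternative 3: The cut is the bond between the homoallylic CH2 and the alkene carbon bearing CH2OH. The Grignard reagent A6, made from iodide 10, adds to the magnesium alkoxide of propargyl alcohol A7 under CuI catalysis, and iodine traps the chelated alkenylmagnesium to give the iodo alcohol A5. The chelate fixes both regiochemistry and geometry, the CH2OH arrives at the right oxidation level (no ester reduction), and the phosphonate alkylation is avoided; in redox economy this road is better. Its weak points are that such additions usually need excess Grignard reagent, here a six-step fragment, and that the bond to the ring B side is still unmade. That second coupling needs either a β-oxygenated alkyl metal, which eliminates readily, or metalation of A5 and epoxide opening after extra protection, with the C5 centre supplied separately. The chosen plan sets against it a single union that joins both halves and fixes the geometry together.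

Key step: step 11

Assumption: 13 and 3 are drawn open-chain although 13 is a lactol mixture and 3 may equilibrate with its cyclic hemiketal; both react through the open forms, and 1 is used as the pure E isomer.

## Route

Step 1
Reactants: 1 (E)-geranylacetone
Product: 3 4-[(1S,2S)-2-hydroxy-2,6,6-trimethylcyclohexyl]butan-2-one, via enol ether 2 (not isolated)
Conditions: squalene–hopene cyclase from Alicyclobacillus acidocaldarius (recombinant E. coli cells), citrate buffer pH 6, sodium dodecyl sulfate, 40 °C; extraction; then 1 M aq. HCl, THF, rt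
Reagents that add atoms: water O
Why: Squalene–hopene cyclases are known to accept 1 (cation–olefin cyclisation): an active-site acid protonates the terminal alkene, the E alkene closes the ring through a chair fold by anti addition and the ketone oxygen traps the cation, which sets chain and oxygen trans and, by the fold that gives natural ring A, should give the (4aS,8aS) enol ether; dilute acid then hydrolyses the enol ether.

Step 2
Reactants: 3 4-[(1S,2S)-2-hydroxy-2,6,6-trimethylcyclohexyl]butan-2-one
Product: 4 4-[(1S,2S)-2,6,6-trimethyl-2-(triethylsilyloxy)cyclohexyl]butan-2-one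
Conditions: TESOTf, 2,6-lutidine, CH2Cl2, −78 → 0 °C
Reagents that add atoms: triethylsilyl trifluoromethanesulfonate CC[Si](CC)(CC)OS(=O)(=O)C(F)(F)F
Why: Silyl triflate silylation of a hindered tertiary alcohol; 2,6-lutidine at low temperature should not enolise the methyl ketone, and any silyl enol ether formed is cleaved in the aqueous work-up.

Step 3
Reactants: 4 4-[(1S,2S)-2,6,6-trimethyl-2-(triethylsilyloxy)cyclohexyl]butan-2-one
Product: 6 triethyl{[(1S,2S)-2-(but-3-yn-1-yl)-1,3,3-trimethylcyclohexyl]oxy}silane, via enol phosphate 5 (not isolated)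
Conditions: LiN(iPr)2 (1.1 equiv), THF, −78 °C; ClP(O)(OEt)2, −78 °C → rt; LiN(iPr)2 (2.3 equiv), −78 °C → rt; H2O
Reagents that add atoms: none
Why: Methyl ketone to terminal alkyne conversion: kinetic deprotonation at the methyl group, O-phosphorylation, then base-induced elimination of diethyl phosphate from the terminal enol phosphate; the silyl ether is inert to lithium amide.

Step 4
Reactants: 6 triethyl{[(1S,2S)-2-(but-3-yn-1-yl)-1,3,3-trimethylcyclohexyl]oxy}silane
Product: 9 (3E)-4-methyl-6-[(1S,2S)-2,6,6-trimethyl-2-(triethylsilyloxy)cyclohexyl]hex-3-en-1-ol, via alkenylalane 7 (not isolated), via lithium alanate 8 (not isolated)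
Conditions: AlMe3 (2 equiv), (C5H5)2ZrCl2 (0.2 equiv), CH2Cl2, 0 °C → rt; volatiles removed; n-BuLi, hexane–THF, −78 °C; ethylene oxide, −78 → 0 °C; aq. Rochelle salt
Reagents that add atoms: trimethylaluminium C[Al](C)C; ethylene oxide C1CO1
Why: Negishi carboalumination adds CH3 and Al syn across the terminal alkyne with Al on the terminal carbon, which fixes the E geometry; the derived alanate opens ethylene oxide with retention at the alkenyl carbon to give the homoallylic alcohol.

Step 5
Reactants: 9 (3E)-4-methyl-6-[(1S,2S)-2,6,6-trimethyl-2-(triethylsilyloxy)cyclohexyl]hex-3-en-1-ol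
Product: 10 triethyl({(1S,2S)-2-[(3E)-6-iodo-3-methylhex-3-en-1-yl]-1,3,3-trimethylcyclohexyl}oxy)silane
Conditions: PPh3, I2, imidazole, CH2Cl2, 0 °C → rt
Reagents that add atoms: iodine II
Why: Appel-type iodination of a primary alcohol by SN2 displacement of the alkoxyphosphonium ion; the neutral conditions leave the silyl ether and the alkene untouched.

Step 6
Reactants: 10 triethyl({(1S,2S)-2-[(3E)-6-iodo-3-methylhex-3-en-1-yl]-1,3,3-trimethylcyclohexyl}oxy)silane; 11 methyl 2-[bis(2,2,2-trifluoroethoxy)phosphoryl]acetate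
Product: 12 methyl (5E)-2-[bis(2,2,2-trifluoroethoxy)phosphoryl]-6-methyl-8-[(1S,2S)-2,6,6-trimethyl-2-(triethylsilyloxy)cyclohexyl]oct-5-enoate (mixture of C2 epimers)
Conditions: NaH, 11 (2.5 equiv), DMF, 0 °C → rt; then 10, 50 °C
Reagents that add atoms: none
Why: SN2 C-alkylation of a sodium phosphonoacetate with a primary iodide; excess 11 suppresses dialkylation, and the new phosphonate stereocentre is of no consequence because it is deprotonated in step 11.

Step 7
Reactants: 13 2-deoxy-L-ribose
Product: 14 (2S,3R)-4-(1,3-dithian-2-yl)butane-1,2,3-triol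
Conditions: propane-1,3-dithiol, conc. aq. HCl, 0 °C → rt
Reagents that add atoms: propane-1,3-dithiol SCCCS
Why: Acid-catalysed dithioacetalisation of the open-chain aldose frees the sugar from its lactol forms and masks C1; C3 and C4 are untouched.

Step 8
Reactants: 14 (2S,3R)-4-(1,3-dithian-2-yl)butane-1,2,3-triol
Product: 15 (1R)-2-(1,3-dithian-2-yl)-1-[(4S)-2,2-dimethyl-1,3-dioxolan-4-yl]ethan-1-ol
Conditions: Me2C(OMe)2, p-TsOH·H2O (cat.), acetone, 0 °C → rt
Reagents that add atoms: 2,2-dimethoxypropane COC(C)(C)OC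
Why: Acid-catalysed transketalisation; the terminal diol gives the monosubstituted dioxolane in preference to the cis-disubstituted 3,4-dioxolane or a dioxane with an axial methyl group, leaving the C3 hydroxyl free.

Step 9
Reactants: 15 (1R)-2-(1,3-dithian-2-yl)-1-[(4S)-2,2-dimethyl-1,3-dioxolan-4-yl]ethan-1-ol
Product: 16 2-{(2R)-2-[(4S)-2,2-dimethyl-1,3-dioxolan-4-yl]-2-[(4-methoxyphenyl)methoxy]ethyl}-1,3-dithiane
Conditions: NaH, 4-MeOC6H4CH2Cl, n-Bu4NI (cat.), THF–DMF, 0 °C → rt
Reagents that add atoms: 4-methoxybenzyl chloride COc1ccc(CCl)cc1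
Why: Williamson etherification of the secondary alkoxide; NaH does not deprotonate the dithiane C–H.

Step 10
Reactants: 16 2-{(2R)-2-[(4S)-2,2-dimethyl-1,3-dioxolan-4-yl]-2-[(4-methoxyphenyl)methoxy]ethyl}-1,3-dithiane
Product: 17 (3R)-3-[(4S)-2,2-dimethyl-1,3-dioxolan-4-yl]-3-[(4-methoxyphenyl)methoxy]propanal
Conditions: MeI, CaCO3, MeCN–H2O (4:1), 40 °C
Reagents that add atoms: water O
Why: S-Alkylative dithiane hydrolysis: methylation turns sulfur into a leaving group and water captures the thionium ion; the buffered neutral medium spares the acetonide and PMB ether and should not cause β-elimination of the aldehyde.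

Step 11
Reactants: 12 methyl (5E)-2-[bis(2,2,2-trifluoroethoxy)phosphoryl]-6-methyl-8-[(1S,2S)-2,6,6-trimethyl-2-(triethylsilyloxy)cyclohexyl]oct-5-enoate; 17 (3R)-3-[(4S)-2,2-dimethyl-1,3-dioxolan-4-yl]-3-[(4-methoxyphenyl)methoxy]propanal
Product: 18 methyl (2Z,5E)-2-{(3R)-3-[(4S)-2,2-dimethyl-1,3-dioxolan-4-yl]-3-[(4-methoxyphenyl)methoxy]propylidene}-6-methyl-8-[(1S,2S)-2,6,6-trimethyl-2-(triethylsilyloxy)cyclohexyl]oct-5-enoate
Conditions: KN(SiMe3)2, 18-crown-6, THF, −78 °C; then 17, −78 °C
Reagents that add atoms: none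
Why: Still–Gennari variant of the Horner–Wadsworth–Emmons olefination. KN(SiMe3)2 deprotonates 12, so both epimers converge on one planar anion, and 18-crown-6 sequesters potassium so that the anion adds to 17 without chelation. Because the bis(trifluoroethyl) phosphonate is strongly electron-poor, the first-formed adduct should collapse through its oxaphosphetane faster than it reverts, which delivers the kinetic alkene with the ester cis to the sugar CH2. The closest known reaction type is the olefination of unbranched aldehydes with α-alkyl bis(trifluoroethyl)phosphonoacetates to Z-trisubstituted enoates. No ring is closed and no stereocentre is created. The selectivity needed is the Z geometry, secured by the trifluoroethyl esters, the dissociated counter-ion and the low temperature. The C3 centre of 17 is β to the aldehyde and cannot epimerise, and the weakly basic stabilised anion at −78 °C should not trigger β-elimination of the PMB-oxy group.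

Step 12
Reactants: 18 methyl (2Z,5E)-2-{(3R)-3-[(4S)-2,2-dimethyl-1,3-dioxolan-4-yl]-3-[(4-methoxyphenyl)methoxy]propylidene}-6-methyl-8-[(1S,2S)-2,6,6-trimethyl-2-(triethylsilyloxy)cyclohexyl]oct-5-enoate
Product: 19 (2Z,5E)-2-{(3R)-3-[(4S)-2,2-dimethyl-1,3-dioxolan-4-yl]-3-[(4-methoxyphenyl)methoxy]propylidene}-6-methyl-8-[(1S,2S)-2,6,6-trimethyl-2-(triethylsilyloxy)cyclohexyl]oct-5-en-1-ol
Conditions: iBu2AlH, CH2Cl2, −78 °C; aq. Rochelle salt
Reagents that add atoms: none
Why: 1,2-Reduction of the enoate by iBu2AlH at low temperature gives the allylic alcohol without conjugate reduction or loss of geometry; ethers, acetonide and silyl ether are inert.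

Step 13
Reactants: 19 (2Z,5E)-2-{(3R)-3-[(4S)-2,2-dimethyl-1,3-dioxolan-4-yl]-3-[(4-methoxyphenyl)methoxy]propylidene}-6-methyl-8-[(1S,2S)-2,6,6-trimethyl-2-(triethylsilyloxy)cyclohexyl]oct-5-en-1-ol
Product: 20 (2S,3R,5Z,9E)-6-(hydroxymethyl)-3-[(4-methoxyphenyl)methoxy]-10-methyl-12-[(1S,2S)-2,6,6-trimethyl-2-(triethylsilyloxy)cyclohexyl]dodeca-5,9-diene-1,2-diol
Conditions: CuCl2·2H2O, MeCN, 0 °C
Reagents that add atoms: none
Why: Lewis-acid-assisted hydrolysis of a terminal isopropylidene acetal, a method known to tolerate silyl and PMB ethers; the hindered tertiary triethylsilyl ether should survive at 0 °C.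

Step 14
Reactants: 20 (2S,3R,5Z,9E)-6-(hydroxymethyl)-3-[(4-methoxyphenyl)methoxy]-10-methyl-12-[(1S,2S)-2,6,6-trimethyl-2-(triethylsilyloxy)cyclohexyl]dodeca-5,9-diene-1,2-diol
Product: 21 (2S,3R,5Z,9E)-1-(tert-butyldimethylsilyloxy)-6-[(tert-butyldimethylsilyloxy)methyl]-3-[(4-methoxyphenyl)methoxy]-10-methyl-12-[(1S,2S)-2,6,6-trimethyl-2-(triethylsilyloxy)cyclohexyl]dodeca-5,9-dien-2-ol
Conditions: TBSCl (2.2 equiv), imidazole, CH2Cl2, 0 °C
Reagents that add atoms: tert-butyldimethylsilyl chloride CC(C)(C)[Si](C)(C)Cl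
Why: Imidazole-promoted silylation is strongly selective for the two primary hydroxyls over the secondary C2 hydroxyl, which is flanked by the PMB-oxy carbon.

Step 15
Reactants: 21 (2S,3R,5Z,9E)-1-(tert-butyldimethylsilyloxy)-6-[(tert-butyldimethylsilyloxy)methyl]-3-[(4-methoxyphenyl)methoxy]-10-methyl-12-[(1S,2S)-2,6,6-trimethyl-2-(triethylsilyloxy)cyclohexyl]dodeca-5,9-dien-2-ol
Product: 22 (3R,5Z,9E)-1-(tert-butyldimethylsilyloxy)-6-[(tert-butyldimethylsilyloxy)methyl]-3-[(4-methoxyphenyl)methoxy]-10-methyl-12-[(1S,2S)-2,6,6-trimethyl-2-(triethylsilyloxy)cyclohexyl]dodeca-5,9-dien-2-one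
Conditions: Dess–Martin periodinane, CH2Cl2, 0 °C → rt
Reagents that add atoms: none
Why: Dess–Martin oxidation of the secondary alcohol under near-neutral conditions; the α-alkoxy centre at C3 is not enolised, and the acetic acid released is tolerated by the silyl and PMB ethers.

Step 16
Reactants: 22 (3R,5Z,9E)-1-(tert-butyldimethylsilyloxy)-6-[(tert-butyldimethylsilyloxy)methyl]-3-[(4-methoxyphenyl)methoxy]-10-methyl-12-[(1S,2S)-2,6,6-trimethyl-2-(triethylsilyloxy)cyclohexyl]dodeca-5,9-dien-2-one
Product: 23 (3R,5Z,9E)-1-(tert-butyldimethylsilyloxy)-6-[(tert-butyldimethylsilyloxy)methyl]-3-hydroxy-10-methyl-12-[(1S,2S)-2,6,6-trimethyl-2-(triethylsilyloxy)cyclohexyl]dodeca-5,9-dien-2-one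
Conditions: DDQ, CH2Cl2–pH 7 phosphate buffer (10:1), 0 °C
Reagents that add atoms: none
Why: Oxidative PMB cleavage by DDQ through benzylic hydride abstraction and hydrolysis of the oxocarbenium ion; silyl ethers, ketone and trisubstituted alkenes are inert in the buffered medium.

Step 17
Reactants: 23 (3R,5Z,9E)-1-(tert-butyldimethylsilyloxy)-6-[(tert-butyldimethylsilyloxy)methyl]-3-hydroxy-10-methyl-12-[(1S,2S)-2,6,6-trimethyl-2-(triethylsilyloxy)cyclohexyl]dodeca-5,9-dien-2-one
Product: 25 (5R)-4-[(tert-butyldimethylsilyloxy)methyl]-5-{(2Z,6E)-3-[(tert-butyldimethylsilyloxy)methyl]-7-methyl-9-[(1S,2S)-2,6,6-trimethyl-2-(triethylsilyloxy)cyclohexyl]nona-2,6-dien-1-yl}furan-2(5H)-one, via acyl ylide ester 24 (not isolated)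
Conditions: Ph3P=C=C=O, toluene, 80 °C
Reagents that add atoms: (triphenylphosphoranylidene)ketene O=C=C=P(c1ccccc1)(c1ccccc1)c1ccccc1
Why: Bestmann ylide chemistry: the hydroxyl adds to the ketene to give the acyl ylide ester, which closes the butenolide by intramolecular Wittig reaction with the adjacent ketone; the lactone oxygen is the original C3 oxygen, so C5 keeps its R configuration, and the neutral conditions avoid enolisation.

Step 18
Reactants: 25 (5R)-4-[(tert-butyldimethylsilyloxy)methyl]-5-{(2Z,6E)-3-[(tert-butyldimethylsilyloxy)methyl]-7-methyl-9-[(1S,2S)-2,6,6-trimethyl-2-(triethylsilyloxy)cyclohexyl]nona-2,6-dien-1-yl}furan-2(5H)-one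
Product: 26 (5R)-4-(hydroxymethyl)-5-{(2Z,6E)-3-(hydroxymethyl)-9-[(1S,2S)-2-hydroxy-2,6,6-trimethylcyclohexyl]-7-methylnona-2,6-dien-1-yl}furan-2(5H)-one
Conditions: HF·pyridine, pyridine, THF, 0 °C → rt
Reagents that add atoms: none
Why: Fluoride cleavage of the two primary TBS ethers and the tertiary TES ether under buffered acidic conditions, chosen because basic fluoride could deprotonate ring B at C5 and racemise it.

## Compound list

1 | (5E)-6,10-dimethylundeca-5,9-dien-2-one, (E)-geranylacetone | CC(=O)CC/C=C(\C)CCC=C(C)C | starting material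
2 | (4aS,8aS)-2,5,5,8a-tetramethyl-4a,5,6,7,8,8a-hexahydro-4H-chromene (not isolated) | CC1=CC[C@H]2C(C)(C)CCC[C@]2(C)O1 | intermediate
3 | 4-[(1S,2S)-2-hydroxy-2,6,6-trimethylcyclohexyl]butan-2-one | CC(=O)CC[C@H]1C(C)(C)CCC[C@]1(C)O | intermediate
4 | 4-[(1S,2S)-2,6,6-trimethyl-2-(triethylsilyloxy)cyclohexyl]butan-2-one | CC(=O)CC[C@H]1C(C)(C)CCC[C@]1(C)O[Si](CC)(CC)CC | intermediate
5 | diethyl 4-[(1S,2S)-2,6,6-trimethyl-2-(triethylsilyloxy)cyclohexyl]but-1-en-2-yl phosphate (not isolated) | C=C(CC[C@H]1C(C)(C)CCC[C@]1(C)O[Si](CC)(CC)CC)OP(=O)(OCC)OCC | intermediate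
6 | triethyl{[(1S,2S)-2-(but-3-yn-1-yl)-1,3,3-trimethylcyclohexyl]oxy}silane | C#CCC[C@H]1C(C)(C)CCC[C@]1(C)O[Si](CC)(CC)CC | intermediate
7 | dimethyl{(1E)-2-methyl-4-[(1S,2S)-2,6,6-trimethyl-2-(triethylsilyloxy)cyclohexyl]but-1-en-1-yl}alane (not isolated) | C[Al](C)/C=C(\C)CC[C@H]1C(C)(C)CCC[C@]1(C)O[Si](CC)(CC)CC | intermediate
8 | lithium butyl(dimethyl){(1E)-2-methyl-4-[(1S,2S)-2,6,6-trimethyl-2-(triethylsilyloxy)cyclohexyl]but-1-en-1-yl}aluminate (not isolated) | [Li+].CCCC[Al-](C)(C)/C=C(\C)CC[C@H]1C(C)(C)CCC[C@]1(C)O[Si](CC)(CC)CC | intermediate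
9 | (3E)-4-methyl-6-[(1S,2S)-2,6,6-trimethyl-2-(triethylsilyloxy)cyclohexyl]hex-3-en-1-ol | OCC/C=C(\C)CC[C@H]1C(C)(C)CCC[C@]1(C)O[Si](CC)(CC)CC | intermediate
10 | triethyl({(1S,2S)-2-[(3E)-6-iodo-3-methylhex-3-en-1-yl]-1,3,3-trimethylcyclohexyl}oxy)silane | ICC/C=C(\C)CC[C@H]1C(C)(C)CCC[C@]1(C)O[Si](CC)(CC)CC | intermediate
11 | methyl 2-[bis(2,2,2-trifluoroethoxy)phosphoryl]acetate | COC(=O)CP(=O)(OCC(F)(F)F)OCC(F)(F)F | starting material
12 | methyl (5E)-2-[bis(2,2,2-trifluoroethoxy)phosphoryl]-6-methyl-8-[(1S,2S)-2,6,6-trimethyl-2-(triethylsilyloxy)cyclohexyl]oct-5-enoate, mixture of C2 epimers | COC(=O)C(CC/C=C(\C)CC[C@H]1C(C)(C)CCC[C@]1(C)O[Si](CC)(CC)CC)P(=O)(OCC(F)(F)F)OCC(F)(F)F | intermediate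
13 | 2-deoxy-L-ribose, (3R,4S)-3,4,5-trihydroxypentanal | O=CC[C@@H](O)[C@@H](O)CO | starting material
14 | (2S,3R)-4-(1,3-dithian-2-yl)butane-1,2,3-triol | S1CCCSC1C[C@@H](O)[C@@H](O)CO | intermediate
15 | (1R)-2-(1,3-dithian-2-yl)-1-[(4S)-2,2-dimethyl-1,3-dioxolan-4-yl]ethan-1-ol | S1CCCSC1C[C@@H](O)[C@@H]1COC(C)(C)O1 | intermediate
16 | 2-{(2R)-2-[(4S)-2,2-dimethyl-1,3-dioxolan-4-yl]-2-[(4-methoxyphenyl)methoxy]ethyl}-1,3-dithiane | S1CCCSC1C[C@H]([C@@H]1COC(C)(C)O1)OCc1ccc(OC)cc1 | intermediate
17 | (3R)-3-[(4S)-2,2-dimethyl-1,3-dioxolan-4-yl]-3-[(4-methoxyphenyl)methoxy]propanal | O=CC[C@H]([C@@H]1COC(C)(C)O1)OCc1ccc(OC)cc1 | intermediate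
18 | methyl (2Z,5E)-2-{(3R)-3-[(4S)-2,2-dimethyl-1,3-dioxolan-4-yl]-3-[(4-methoxyphenyl)methoxy]propylidene}-6-methyl-8-[(1S,2S)-2,6,6-trimethyl-2-(triethylsilyloxy)cyclohexyl]oct-5-enoate | COC(=O)/C(=C\C[C@H]([C@@H]1COC(C)(C)O1)OCc1ccc(OC)cc1)CC/C=C(\C)CC[C@H]1C(C)(C)CCC[C@]1(C)O[Si](CC)(CC)CC | intermediate
19 | (2Z,5E)-2-{(3R)-3-[(4S)-2,2-dimethyl-1,3-dioxolan-4-yl]-3-[(4-methoxyphenyl)methoxy]propylidene}-6-methyl-8-[(1S,2S)-2,6,6-trimethyl-2-(triethylsilyloxy)cyclohexyl]oct-5-en-1-ol | OC/C(=C\C[C@H]([C@@H]1COC(C)(C)O1)OCc1ccc(OC)cc1)CC/C=C(\C)CC[C@H]1C(C)(C)CCC[C@]1(C)O[Si](CC)(CC)CC | intermediate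
20 | (2S,3R,5Z,9E)-6-(hydroxymethyl)-3-[(4-methoxyphenyl)methoxy]-10-methyl-12-[(1S,2S)-2,6,6-trimethyl-2-(triethylsilyloxy)cyclohexyl]dodeca-5,9-diene-1,2-diol | OC/C(=C\C[C@H]([C@@H](O)CO)OCc1ccc(OC)cc1)CC/C=C(\C)CC[C@H]1C(C)(C)CCC[C@]1(C)O[Si](CC)(CC)CC | intermediate
21 | (2S,3R,5Z,9E)-1-(tert-butyldimethylsilyloxy)-6-[(tert-butyldimethylsilyloxy)methyl]-3-[(4-methoxyphenyl)methoxy]-10-methyl-12-[(1S,2S)-2,6,6-trimethyl-2-(triethylsilyloxy)cyclohexyl]dodeca-5,9-dien-2-ol | CC(C)(C)[Si](C)(C)OC/C(=C\C[C@H]([C@@H](O)CO[Si](C)(C)C(C)(C)C)OCc1ccc(OC)cc1)CC/C=C(\C)CC[C@H]1C(C)(C)CCC[C@]1(C)O[Si](CC)(CC)CC | intermediate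
22 | (3R,5Z,9E)-1-(tert-butyldimethylsilyloxy)-6-[(tert-butyldimethylsilyloxy)methyl]-3-[(4-methoxyphenyl)methoxy]-10-methyl-12-[(1S,2S)-2,6,6-trimethyl-2-(triethylsilyloxy)cyclohexyl]dodeca-5,9-dien-2-one | CC(C)(C)[Si](C)(C)OC/C(=C\C[C@H](C(=O)CO[Si](C)(C)C(C)(C)C)OCc1ccc(OC)cc1)CC/C=C(\C)CC[C@H]1C(C)(C)CCC[C@]1(C)O[Si](CC)(CC)CC | intermediate
23 | (3R,5Z,9E)-1-(tert-butyldimethylsilyloxy)-6-[(tert-butyldimethylsilyloxy)methyl]-3-hydroxy-10-methyl-12-[(1S,2S)-2,6,6-trimethyl-2-(triethylsilyloxy)cyclohexyl]dodeca-5,9-dien-2-one | CC(C)(C)[Si](C)(C)OC/C(=C\C[C@H](C(=O)CO[Si](C)(C)C(C)(C)C)O)CC/C=C(\C)CC[C@H]1C(C)(C)CCC[C@]1(C)O[Si](CC)(CC)CC | intermediate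
24 | (3R,5Z,9E)-1-(tert-butyldimethylsilyloxy)-6-[(tert-butyldimethylsilyloxy)methyl]-10-methyl-2-oxo-12-[(1S,2S)-2,6,6-trimethyl-2-(triethylsilyloxy)cyclohexyl]dodeca-5,9-dien-3-yl (triphenylphosphoranylidene)acetate (not isolated) | CC(C)(C)[Si](C)(C)OC/C(=C\C[C@H](C(=O)CO[Si](C)(C)C(C)(C)C)OC(=O)C=P(c1ccccc1)(c1ccccc1)c1ccccc1)CC/C=C(\C)CC[C@H]1C(C)(C)CCC[C@]1(C)O[Si](CC)(CC)CC | intermediate
25 | (5R)-4-[(tert-butyldimethylsilyloxy)methyl]-5-{(2Z,6E)-3-[(tert-butyldimethylsilyloxy)methyl]-7-methyl-9-[(1S,2S)-2,6,6-trimethyl-2-(triethylsilyloxy)cyclohexyl]nona-2,6-dien-1-yl}furan-2(5H)-one | CC(C)(C)[Si](C)(C)OC/C(=C\C[C@H]1OC(=O)C=C1CO[Si](C)(C)C(C)(C)C)CC/C=C(\C)CC[C@H]1C(C)(C)CCC[C@]1(C)O[Si](CC)(CC)CC | intermediate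
26 | (5R)-4-(hydroxymethyl)-5-{(2Z,6E)-3-(hydroxymethyl)-9-[(1S,2S)-2-hydroxy-2,6,6-trimethylcyclohexyl]-7-methylnona-2,6-dien-1-yl}furan-2(5H)-one | C/C(=C\CC/C(=C/C[C@H]1OC(=O)C=C1CO)CO)CC[C@H]1C(C)(C)CCC[C@]1(C)O | target

## Step count and least certain steps

Total: 18 steps. Longest linear sequence: 14 steps (steps 1–6 and 11–18, from 1). The sugar branch (steps 7–10) has 4 steps.

Step 11 (key step). The Z selectivity may erode, because the long α-substituent can slow oxaphosphetane collapse relative to reversal of the adduct. Base-induced β-elimination of the PMB-oxy group from 17 is a second risk. Upstream, the alkylation that makes 12 (step 6) may be inefficient because the trifluoroethyl phosphonate anion is a weak nucleophile. The fallback sets out from 17 and 10 and returns at 18, bypassing 12. α-Bromination of 11 would give methyl bromo[bis(2,2,2-trifluoroethoxy)phosphoryl]acetate F1. Its olefination with 17 (KOt-Bu, 18-crown-6, THF, −78 °C) is a known route to bromo enoates with the ester cis to the aldehyde-derived carbon, here methyl (2E,5R)-2-bromo-5-[(4S)-2,2-dimethyl-1,3-dioxolan-4-yl]-5-[(4-methoxyphenyl)methoxy]pent-2-enoate F2. Lithium–iodine exchange of 10 (t-BuLi, Et2O, −78 °C) and trapping with B-methoxy-9-borabicyclo[3.3.1]nonane would give the lithium alkyl(methoxy)borate F3. A B-alkyl Suzuki–Miyaura coupling of F3 with F2 (PdCl2(dppf), aq. K3PO4, DMF) would then give 18 with retention of geometry.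

Step 1. The enzyme may convert the short C13 substrate slowly, lose part of the cation to deprotonation (monocyclic dihydroionones), or fall short of full enantiopurity. The fallback sets out from 1 and returns at 3. Cyclisation with SnCl4 in CH2Cl2 at −78 °C would give the racemic enol ether rac-(4aS,8aS)-2,5,5,8a-tetramethyl-4a,5,6,7,8,8a-hexahydro-4H-chromene F4. Dilute acid hydrolysis would give the racemic hydroxy ketone rac-4-[(1S,2S)-2-hydroxy-2,6,6-trimethylcyclohexyl]butan-2-one F5, which would be resolved by preparative chromatography on a chiral stationary phase to give 3.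

Step 4. The carboalumination is dependable; the weak stage is alkenyl transfer from the alanate to ethylene oxide, which may be slow and compete with butyl transfer or epoxide oligomerisation. The fallback sets out from 6 (through 7) and returns at 9. Quenching alane 7 with iodine would give the alkenyl iodide triethyl({(1S,2S)-2-[(3E)-4-iodo-3-methylbut-3-en-1-yl]-1,3,3-trimethylcyclohexyl}oxy)silane F6. Suzuki–Miyaura coupling with vinylboronic acid pinacol ester (Pd(PPh3)4, aq. K3PO4, THF) would give the diene triethyl({(1S,2S)-1,3,3-trimethyl-2-[(3E)-3-methylhexa-3,5-dien-1-yl]cyclohexyl}oxy)silane F7. Hydroboration of the terminal alkene with disiamylborane and oxidation (NaOH, H2O2) would then give 9.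

Step 13. The triethylsilyl ether may be lost together with the acetonide, giving mixtures. The fallback sets out from 19 and returns at 22. Both groups would be removed on purpose (p-TsOH·H2O, MeOH, rt) to give the tetraol (2S,3R,5Z,9E)-6-(hydroxymethyl)-12-[(1S,2S)-2-hydroxy-2,6,6-trimethylcyclohexyl]-3-[(4-methoxyphenyl)methoxy]-10-methyldodeca-5,9-diene-1,2-diol F8. Primary-selective silylation (TBSCl, imidazole) would give the bis-silyl ether (2S,3R,5Z,9E)-1-(tert-butyldimethylsilyloxy)-6-[(tert-butyldimethylsilyloxy)methyl]-12-[(1S,2S)-2-hydroxy-2,6,6-trimethylcyclohexyl]-3-[(4-methoxyphenyl)methoxy]-10-methyldodeca-5,9-dien-2-ol F9. Dess–Martin oxidation, which leaves the tertiary alcohol alone, would give the ketone (3R,5Z,9E)-1-(tert-butyldimethylsilyloxy)-6-[(tert-butyldimethylsilyloxy)methyl]-12-[(1S,2S)-2-hydroxy-2,6,6-trimethylcyclohexyl]-3-[(4-methoxyphenyl)methoxy]-10-methyldodeca-5,9-dien-2-one F10. Silylation of its only remaining hydroxyl (TESOTf, 2,6-lutidine, −78 °C) would give 22.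

Step 17. Addition of the hindered secondary hydroxyl to the ylide may be slow, and prolonged heating may enolise the α-hydroxy ketone (epimerisation at C3 or α-ketol shift). The fallback sets out from 23 and returns at 25. Acylation with diethylphosphonoacetic acid (EDC·HCl, DMAP, CH2Cl2) would give the phosphonoacetate (3R,5Z,9E)-1-(tert-butyldimethylsilyloxy)-6-[(tert-butyldimethylsilyloxy)methyl]-10-methyl-2-oxo-12-[(1S,2S)-2,6,6-trimethyl-2-(triethylsilyloxy)cyclohexyl]dodeca-5,9-dien-3-yl (diethoxyphosphoryl)acetate F11. An intramolecular Horner–Wadsworth–Emmons reaction under Masamune–Roush conditions (LiCl, iPr2NEt, MeCN, rt) would then close ring B to give 25.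

## Further compounds

F1 | step 11 | methyl bromo[bis(2,2,2-trifluoroethoxy)phosphoryl]acetate (racemic, configurationally labile) | COC(=O)C(Br)P(=O)(OCC(F)(F)F)OCC(F)(F)F
F2 | step 11 | methyl (2E,5R)-2-bromo-5-[(4S)-2,2-dimethyl-1,3-dioxolan-4-yl]-5-[(4-methoxyphenyl)methoxy]pent-2-enoate | COC(=O)/C(Br)=C\C[C@H]([C@@H]1COC(C)(C)O1)OCc1ccc(OC)cc1
F3 | step 11 | lithium methoxy{(3E)-4-methyl-6-[(1S,2S)-2,6,6-trimethyl-2-(triethylsilyloxy)cyclohexyl]hex-3-en-1-yl}-9-borabicyclo[3.3.1]nonan-9-uide | [Li+].CO[B-]1(CC/C=C(\C)CC[C@H]2C(C)(C)CCC[C@]2(C)O[Si](CC)(CC)CC)C2CCCC1CCC2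
F4 | step 1 | rac-(4aS,8aS)-2,5,5,8a-tetramethyl-4a,5,6,7,8,8a-hexahydro-4H-chromene (1:1 mixture of enantiomers) | CC1=CC[C@H]2C(C)(C)CCC[C@]2(C)O1.CC1=CC[C@@H]2C(C)(C)CCC[C@@]2(C)O1
F5 | step 1 | rac-4-[(1S,2S)-2-hydroxy-2,6,6-trimethylcyclohexyl]butan-2-one (1:1 mixture of enantiomers) | CC(=O)CC[C@H]1C(C)(C)CCC[C@]1(C)O.CC(=O)CC[C@@H]1C(C)(C)CCC[C@@]1(C)O
F6 | step 4 | triethyl({(1S,2S)-2-[(3E)-4-iodo-3-methylbut-3-en-1-yl]-1,3,3-trimethylcyclohexyl}oxy)silane | I/C=C(\C)CC[C@H]1C(C)(C)CCC[C@]1(C)O[Si](CC)(CC)CC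
F7 | step 4 | triethyl({(1S,2S)-1,3,3-trimethyl-2-[(3E)-3-methylhexa-3,5-dien-1-yl]cyclohexyl}oxy)silane | C=C/C=C(\C)CC[C@H]1C(C)(C)CCC[C@]1(C)O[Si](CC)(CC)CC
F8 | step 13 | (2S,3R,5Z,9E)-6-(hydroxymethyl)-12-[(1S,2S)-2-hydroxy-2,6,6-trimethylcyclohexyl]-3-[(4-methoxyphenyl)methoxy]-10-methyldodeca-5,9-diene-1,2-diol | OC/C(=C\C[C@H]([C@@H](O)CO)OCc1ccc(OC)cc1)CC/C=C(\C)CC[C@H]1C(C)(C)CCC[C@]1(C)O
F9 | step 13 | (2S,3R,5Z,9E)-1-(tert-butyldimethylsilyloxy)-6-[(tert-butyldimethylsilyloxy)methyl]-12-[(1S,2S)-2-hydroxy-2,6,6-trimethylcyclohexyl]-3-[(4-methoxyphenyl)methoxy]-10-methyldodeca-5,9-dien-2-ol | CC(C)(C)[Si](C)(C)OC/C(=C\C[C@H]([C@@H](O)CO[Si](C)(C)C(C)(C)C)OCc1ccc(OC)cc1)CC/C=C(\C)CC[C@H]1C(C)(C)CCC[C@]1(C)O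
F10 | step 13 | (3R,5Z,9E)-1-(tert-butyldimethylsilyloxy)-6-[(tert-butyldimethylsilyloxy)methyl]-12-[(1S,2S)-2-hydroxy-2,6,6-trimethylcyclohexyl]-3-[(4-methoxyphenyl)methoxy]-10-methyldodeca-5,9-dien-2-one | CC(C)(C)[Si](C)(C)OC/C(=C\C[C@H](C(=O)CO[Si](C)(C)C(C)(C)C)OCc1ccc(OC)cc1)CC/C=C(\C)CC[C@H]1C(C)(C)CCC[C@]1(C)O
F11 | step 17 | (3R,5Z,9E)-1-(tert-butyldimethylsilyloxy)-6-[(tert-butyldimethylsilyloxy)methyl]-10-methyl-2-oxo-12-[(1S,2S)-2,6,6-trimethyl-2-(triethylsilyloxy)cyclohexyl]dodeca-5,9-dien-3-yl (diethoxyphosphoryl)acetate | CC(C)(C)[Si](C)(C)OC/C(=C\C[C@H](C(=O)CO[Si](C)(C)C(C)(C)C)OC(=O)CP(=O)(OCC)OCC)CC/C=C(\C)CC[C@H]1C(C)(C)CCC[C@]1(C)O[Si](CC)(CC)CC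
A1 | alternative 1 | (4aS,8aS)-2,5,5,8a-tetramethyl-4a,5,6,7,8,8a-hexahydro-4H-chromene (identical with 2) | CC1=CC[C@H]2C(C)(C)CCC[C@]2(C)O1
A2 | alternative 2 | (5R)-4-[(tert-butyldimethylsilyloxy)methyl]-5-{(2Z,6E)-3-[(tert-butyldimethylsilyloxy)methyl]-9-[(1S,2S)-2-hydroxy-2,6,6-trimethylcyclohexyl]-7-methylnona-2,6-dien-1-yl}furan-2(5H)-one | C/C(=C\CC/C(=C/C[C@H]1OC(=O)C=C1CO[Si](C)(C)C(C)(C)C)CO[Si](C)(C)C(C)(C)C)CC[C@H]1C(C)(C)CCC[C@]1(C)O
A3 | alternative 2 | (1S,2S)-2-[(3E,7Z)-7-{[(tert-butyldimethylsilyl)oxy]methyl}-8-iodo-3-methylocta-3,7-dien-1-yl]-1,3,3-trimethylcyclohexan-1-ol | I/C=C(\CO[Si](C)(C)C(C)(C)C)CC/C=C(\C)CC[C@H]1C(C)(C)CCC[C@]1(C)O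
A4 | alternative 2 | 1,3-dioxoisoindolin-2-yl 2-[(2R)-3-{[(tert-butyldimethylsilyl)oxy]methyl}-5-oxo-2,5-dihydrofuran-2-yl]acetate | O=C(C[C@H]1OC(=O)C=C1CO[Si](C)(C)C(C)(C)C)ON1C(=O)c2ccccc2C1=O
A5 | alternative 3 | (2Z,5E)-2-(iodomethylidene)-6-methyl-8-[(1S,2S)-2,6,6-trimethyl-2-(triethylsilyloxy)cyclohexyl]oct-5-en-1-ol | OC/C(=C\I)CC/C=C(\C)CC[C@H]1C(C)(C)CCC[C@]1(C)O[Si](CC)(CC)CC
A6 | alternative 3 | {(3E)-4-methyl-6-[(1S,2S)-2,6,6-trimethyl-2-(triethylsilyloxy)cyclohexyl]hex-3-en-1-yl}magnesium iodide | I[Mg]CC/C=C(\C)CC[C@H]1C(C)(C)CCC[C@]1(C)O[Si](CC)(CC)CC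
A7 | alternative 3 | prop-2-yn-1-ol | C#CCO
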